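The vessel is closed, stirred and held at one temperature. The alder flask repeats the larch charge, but the larch run was read to 110 min and alder is asked at 220 min.

| setting | larch | oak | cedar | birch | alder |
|---|---|---|---|---|---|
| substrate | 1.00 M | 1.00 M | 3.00 M | 1.00 M | 1.00 M |
| partner | 1.10 M | 0.550 M | 1.10 M | 1.10 M | 1.10 M |
| product |  |  |  | 0.500 M |  |
| time |  |  |  |  | 220 min |

| larch run: time / min | larch run: [product] / M | oak run: time / min | oak run: [product] / M | cedar run: time / min | cedar run: [product] / M | birch run: time / min | birch run: [product] / M |
|---|---|---|---|---|---|---|---|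
| 8.4 | 0.311 | 8.4 | 0.162 | 8.4 | 0.635 | 8.4 | 0.809 |
| 25 | 0.522 | 25 | 0.283 | 25 | 0.859 | 25 | 1.016 |
| 49 | 0.620 | 49 | 0.337 | 49 | 0.924 | 49 | 1.114 |
| 77 | 0.648 | 77 | 0.357 | 77 | 0.951 | 77 | 1.166 |
| 110 | 0.677 | 110 | 0.364 | 110 | 0.950 | 110 | 1.187 |

(each reading ± 0.005 M)

1. reaction order in [substrate] at the outset, round the charge of the larch run, defined at two percent of the substrate turned into product (one fixed amount of product, the same in the runs compared)
2. reaction order in [partner] at the outset, round the charge of the larch run, defined at two percent of the substrate turned into product
3. product in the alder run at 220 min, as a share of the substrate charged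

- Overall: substrate + partner -> product.
- Constant volume, constant temperature.
- A reading of a species includes what of it is bound.
- "The second partner" is partner.
- An order is taken over about fifteen percent of the charge, up and down.

For alder I need what a dying rate still has to give, so I replace the larch curve by its mean rates and set each at mid-span. From 25 min to 49 min the mean is 0.00408 M min⁻¹, and from 77 min to 110 min it is 8.79 × 10⁻⁴ M min⁻¹, with a scatter of 2.14 × 10⁻⁴ M min⁻¹. Taking the fall as exponential gives the tail time, the time in which the rate falls by a factor e, of 36.8 min. The larch rate at 110 min is then 5.61 × 10⁻⁴ M min⁻¹, and up to 220 min it adds 0.0196 M. My figure for alder is therefore 69.7 % of the substrate charged.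

The forecast gives 0.9, 1 and 70 %, reached by another road: “This fits partner, or something tied to it, being lost in a parallel first-order path.”

The flask gives 1.0, 1.1 and 70.3 %.

    2 partner ⇌ reagent dimer, settled at all times (14.60 M⁻¹)
    substrate + reagent dimer → product + partner (0.1332 M⁻¹ min⁻¹)
    2 substrate → homo dimer (0.01464 M⁻¹ min⁻¹)
    partner → lost reagent (0.02358 min⁻¹)

The alder run ends 0.0257 M above the last larch reading, against my 0.0196 M, and that reading has a scatter of 0.005 M. Carried to oak, the tail time 36.8 min turns the mean rate from 49 min to 77 min into 0.368 M at 110 min, and oak reads 0.364 M. In the alder run, 42 % of the missing product is lost to the conversion of substrate into homo dimer: without that conversion the alder run gives 82.8 % instead of 70.3 %.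

The data stem from a simulated flask with made-up constants.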